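The six-membered carbocycle (C1–C6) cis-fused to the cyclobutane (C1, C6, C7, C8), with methyls at C1, C3, C5, C7 and C8, is a folded polypropionate tetraene. The route rests on breaking C7–C8 and C1–C6 together. A Negishi coupling assembles the (E,Z,Z,E)-tetraenyl pyrone, which closes in the same flask by 8π-conrotatory and then 6π-disrotatory electrocyclization. This copy of the presumed biosynthesis forms both carbocycles and four contiguous stereocentres from an acyclic, stereocentre-free precursor. Singlet oxygen then bridges C2 and C5 from the convex face, and a chiral-base Kornblum–DeLaMare kinetic resolution of the racemic endoperoxide leaves the required enantiomer.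

Key step: step 8

Assumption: the sense of the final kinetic resolution cannot be predicted with confidence; the quinidine-derived catalyst is taken to consume the unwanted antipode, and its quinine-derived pseudoenantiomer is used instead if a trial run shows the opposite sense.

Remark: 18, 19 and 20 are racemic and their SMILES show the enantiomer of the target series. Atom numbers C1–C8 are those of the bicyclo[4.2.0]octadiene 19 (C1/C6 ring fusion, C7 carries the pyrone, C8 is CH–Me).

Step 1
Reactants: 1 prop-2-yn-1-ol
Product: 3 (Z)-3-iodo-2-methylprop-2-en-1-ol, via alkenylmagnesium alkoxide 2 (not isolated)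
Conditions: MeMgBr (3 equiv), CuI (10 mol %), Et2O, −10 °C → rt; then I2, −10 °C
Reagents that add atoms: methylmagnesium bromide C[Mg]Br; iodine II
Why: Copper-catalysed, alkoxide-directed anti-carbomagnesiation places the methyl on C2 and magnesium on C3 cis to the CH2O group within a chelate, and iodinolysis with retention should fix the Z geometry (I cis to CH2OH).

Step 2
Reactants: 3 (Z)-3-iodo-2-methylprop-2-en-1-ol
Product: 5 ethyl (2E,4Z)-5-iodo-2,4-dimethylpenta-2,4-dienoate, via (Z)-3-iodo-2-methylprop-2-enal 4 (not isolated)
Conditions: MnO2 (10 equiv), Ph3P=C(Me)CO2Et (1.3 equiv), CH2Cl2, rt, dark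
Reagents that add atoms: ethyl 2-(triphenylphosphoranylidene)propanoate CCOC(=O)C(C)=P(c1ccccc1)(c1ccccc1)c1ccccc1
Why: Tandem allylic oxidation–Wittig olefination traps the isomerisation-prone Z-iodoenal as it forms, and the stabilised α-methyl ylide should give the E-trisubstituted enoate while the iodoalkene geometry is untouched.

Step 3
Reactants: 5 ethyl (2E,4Z)-5-iodo-2,4-dimethylpenta-2,4-dienoate
Product: 6 (2E,4Z)-5-iodo-2,4-dimethylpenta-2,4-dienoic acid
Conditions: LiOH·H2O, THF/MeOH/H2O, rt; then 1 M HCl
Reagents that add atoms: lithium hydroxide [Li+].[OH-]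
Why: Ester saponification (acyl substitution) at room temperature should leave both alkene geometries and the vinylic iodide intact, since no stereocentre is involved and addition–elimination at the remote iodide is slow under these conditions.

Step 4
Reactants: 6 (2E,4Z)-5-iodo-2,4-dimethylpenta-2,4-dienoic acid; 7 methyl 2-methyl-3-oxopentanoate
Product: 10 methyl (6E,8Z)-9-iodo-2,4,6,8-tetramethyl-3,5-dioxonona-6,8-dienoate (mixture of C2/C4 epimers and enol forms), via acyl imidazolide 8 (not isolated), via keto ester dianion 9 (not isolated)
Conditions: 6, CDI, THF, rt; separately 7, NaH then n-BuLi, THF, 0 °C (3 equiv of dianion); add 8 at −78 °C, → −20 °C; aq. NH4Cl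
Reagents that add atoms: none
Why: Claisen-type γ-C-acylation of a β-keto ester 1,3-dianion, whose more reactive terminal carbanion attacks the activated acyl imidazolide in the 1,2 sense rather than the hindered α-methyl dienoyl system in a conjugate sense; the C2/C4 centres are erased on cyclisation.

Step 5
Reactants: 10 methyl (6E,8Z)-9-iodo-2,4,6,8-tetramethyl-3,5-dioxonona-6,8-dienoate
Product: 11 4-hydroxy-6-[(2E,4Z)-5-iodo-4-methylpenta-2,4-dien-2-yl]-3,5-dimethyl-2H-pyran-2-one
Conditions: DBU (2 equiv), toluene, 60 °C; then 1 M HCl
Reagents that add atoms: none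
Why: Base-mediated enol-lactonisation (6-exo-trig acyl substitution of the C5 enol oxygen on the methyl ester) should give the 4-hydroxy-2-pyrone, and the alkenyl iodide cannot eliminate because its neighbouring carbon bears no hydrogen.

Step 6
Reactants: 11 4-hydroxy-6-[(2E,4Z)-5-iodo-4-methylpenta-2,4-dien-2-yl]-3,5-dimethyl-2H-pyran-2-one
Product: 12 6-[(2E,4Z)-5-iodo-4-methylpenta-2,4-dien-2-yl]-2-methoxy-3,5-dimethyl-4H-pyran-4-one
Conditions: MeOTf (2 equiv), CH2Cl2, rt; aq. NaHCO3
Reagents that add atoms: methyl trifluoromethanesulfonate COS(=O)(=O)C(F)(F)F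
Why: Regioselective O-methylation under neutral conditions, in which the hard electrophile alkylates the most basic site (the lactone carbonyl oxygen) to a 2-methoxy-4-hydroxypyrylium ion that loses a proton to the α-methoxy-γ-pyrone rather than the 4-methoxy-2-pyrone favoured by the anion.

Step 7
Reactants: 13 (E)-2-methylbut-2-enal (tiglic aldehyde)
Product: 14 (2Z,4E)-2-iodo-4-methylhexa-2,4-diene
Conditions: EtPPh3I, n-BuLi, THF, rt; I2, −78 °C; NaHMDS, −20 °C; then 13, −78 °C → rt; kept as a pentane solution (volatile)
Reagents that add atoms: ethyltriphenylphosphonium iodide CC[P+](c1ccccc1)(c1ccccc1)c1ccccc1.[I-]; iodine II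
Why: Stork–Zhao-type Wittig olefination with the α-iodo ylide, which reacts under kinetic control through the cis-oxaphosphetane and should set the Z alkene (I cis to the dienyl chain) while the E alkene of 13 is carried through.

Step 8
Reactants: 14 (2Z,4E)-2-iodo-4-methylhexa-2,4-diene; 12 6-[(2E,4Z)-5-iodo-4-methylpenta-2,4-dien-2-yl]-2-methoxy-3,5-dimethyl-4H-pyran-4-one
Product: 19 racemic 2-methoxy-3,5-dimethyl-6-(1,3,5,7,8-pentamethylbicyclo[4.2.0]octa-2,4-dien-7-yl)-4H-pyran-4-one (cis-fused; pyrone and H-8 on the diene-ring face of the cyclobutane; methyls at C1, C7 and C8 on the other), via dienyllithium 15 (not isolated), via dienylzinc bromide 16 (not isolated), via tetraene 17 (not isolated), via cyclooctatriene 18 (not isolated)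
Conditions: 14, t-BuLi (2.1 equiv), Et2O, −78 °C; ZnBr2 (THF), −78 → 0 °C; 12, Pd(PPh3)4 (5 mol %), THF, rt, dark; then 45 °C; chromatography
Reagents that add atoms: none
Why: Iodine–lithium exchange, transmetalation to zinc and Negishi alkenyl–alkenyl coupling all proceed with retention and should deliver the (2E,4Z,6Z,8E)-tetraene 17, whose helical conformer undergoes thermal 8π conrotatory electrocyclization to cyclooctatriene 18 and then 6π disrotatory electrocyclization to 19. The closest known reaction type is the 8π/6π electrocyclization cascade of (E,Z,Z,E)-tetraenes to bicyclo[4.2.0]octadienes. The eight-membered ring closes by bonding the two tetraene termini (C7–C8) in conrotatory mode, and the cyclohexadiene and cyclobutane close together by bonding the termini of the ring triene (C1–C6) in disrotatory mode, which allows only the cis fusion. C7 and C8 are set by conrotation acting on the E geometry of both terminal alkenes, so that the two outward groups (pyrone and the C8 methyl) become trans and the C7 and C8 methyls cis, while C1 and C6 are set by disrotation. The relation of C7/C8 to the ring fusion is not kinetically enforced but under thermodynamic control, because the 6π closure is reversible near the reaction temperature; the wanted diastereomer is therefore separated and any epimeric bicycle is re-equilibrated through 18 on warming. The step needs intact Z,Z geometry at the two central alkenes, which the retentive low-temperature metalation and room-temperature coupling secure, and it gives the racemate because the two helical senses of achiral 17 are equally populated.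

Step 9
Reactants: 19 racemic bicyclo[4.2.0]octadiene
Product: 20 racemic 2-methoxy-3,5-dimethyl-6-(1,3,4,5,10-pentamethyl-7,8-dioxatricyclo[4.2.2.0^2,5]dec-9-en-3-yl)-4H-pyran-4-one (configuration of 19 retained; O–O bridge anti to the cyclobutane carbons C3/C4)
Conditions: O2, methylene blue (1 mol %), CH2Cl2, orange LED (λ > 550 nm), −20 °C
Reagents that add atoms: dioxygen O=O
Why: Singlet-oxygen [4+2] cycloaddition to the s-cis cyclohexadiene sets both peroxide carbons (C2 and C5 of 19) suprafacially, and attack should occur on the convex face because the concave face is covered by the cyclobutane and its endo pyrone; long-wavelength sensitisation leaves the pyrone unexcited.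

Step 10
Reactants: 20 racemic endoperoxide
Product: 21 target, CNP0183511.1 (single enantiomer, recovered unreacted)
Conditions: 9-O-acetylcupreidine (10 mol %), CH2Cl2, 0 °C, run to about 55–60 % conversion; chromatography
Reagents that add atoms: none
Why: Catalytic enantioselective Kornblum–DeLaMare rearrangement used as a kinetic resolution, in which the bifunctional cinchona base removes the single peroxide α-hydrogen (H-6; the other peroxide carbon is quaternary) of one enantiomer faster and turns it into a polar γ-hydroxy enone, so that the other enantiomer should be recovered enriched with its six stereocentres untouched.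

Compound list

1 | prop-2-yn-1-ol | C#CCO | starting material
2 | bromomagnesium (Z)-3-(bromomagnesio)-2-methylprop-2-en-1-olate | Br[Mg]OC/C(C)=C\[Mg]Br | intermediate
3 | (Z)-3-iodo-2-methylprop-2-en-1-ol | OC/C(C)=C\I | intermediate
4 | (Z)-3-iodo-2-methylprop-2-enal | O=C/C(C)=C\I | intermediate
5 | ethyl (2E,4Z)-5-iodo-2,4-dimethylpenta-2,4-dienoate | CCOC(=O)/C(C)=C/C(C)=C\I | intermediate
6 | (2E,4Z)-5-iodo-2,4-dimethylpenta-2,4-dienoic acid | OC(=O)/C(C)=C/C(C)=C\I | intermediate
7 | methyl 2-methyl-3-oxopentanoate | CCC(=O)C(C)C(=O)OC | starting material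
8 | (2E,4Z)-1-(imidazol-1-yl)-5-iodo-2,4-dimethylpenta-2,4-dien-1-one | O=C(n1ccnc1)/C(C)=C/C(C)=C\I | intermediate
9 | sodium lithium dianion of methyl 2-methyl-3-oxopentanoate | C[CH-]C(=O)[C-](C)C(=O)OC.[Na+].[Li+] | intermediate
10 | methyl (6E,8Z)-9-iodo-2,4,6,8-tetramethyl-3,5-dioxonona-6,8-dienoate | COC(=O)C(C)C(=O)C(C)C(=O)/C(C)=C/C(C)=C\I | intermediate
11 | 4-hydroxy-6-[(2E,4Z)-5-iodo-4-methylpenta-2,4-dien-2-yl]-3,5-dimethyl-2H-pyran-2-one | CC1=C(O)C(C)=C(/C(C)=C/C(C)=C\I)OC1=O | intermediate
12 | 6-[(2E,4Z)-5-iodo-4-methylpenta-2,4-dien-2-yl]-2-methoxy-3,5-dimethyl-4H-pyran-4-one | COc1oc(/C(C)=C/C(C)=C\I)c(C)c(=O)c1C | intermediate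
13 | (E)-2-methylbut-2-enal | C/C=C(C)/C=O | starting material
14 | (2Z,4E)-2-iodo-4-methylhexa-2,4-diene | C/C=C(C)/C=C(C)\I | intermediate
15 | (4-methylhexa-2,4-dien-2-yl)lithium, Li cis to C4, 4E | C/C=C(C)/C=C(C)\[Li] | intermediate
16 | [(2Z,4E)-4-methylhexa-2,4-dien-2-yl]zinc bromide | C/C=C(C)/C=C(C)\[Zn]Br | intermediate
17 | 2-methoxy-3,5-dimethyl-6-[(2E,4Z,6Z,8E)-4,6,8-trimethyldeca-2,4,6,8-tetraen-2-yl]-4H-pyran-4-one | COc1oc(/C(C)=C/C(C)=C\C(C)=C/C(C)=C/C)c(C)c(=O)c1C | intermediate
18 | racemic 2-methoxy-3,5-dimethyl-6-(1,3,5,7,8-pentamethylcycloocta-2,4,6-trien-1-yl)-4H-pyran-4-one, pyrone at C1 trans to the C8 methyl | COc1oc([C@@]2(C)[C@H](C)/C(C)=C\C(C)=C/C(C)=C\2)c(C)c(=O)c1C | intermediate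
19 | racemic 2-methoxy-3,5-dimethyl-6-(1,3,5,7,8-pentamethylbicyclo[4.2.0]octa-2,4-dien-7-yl)-4H-pyran-4-one, cis-fused, pyrone endo, C1/C7/C8 methyls mutually cis | COc1oc([C@@]2(C)[C@H](C)[C@@]3(C)C=C(C)C=C(C)[C@@H]23)c(C)c(=O)c1C | intermediate
20 | racemic 2-methoxy-3,5-dimethyl-6-(1,3,4,5,10-pentamethyl-7,8-dioxatricyclo[4.2.2.0^2,5]dec-9-en-3-yl)-4H-pyran-4-one, peroxide anti to the cyclobutane | COc1oc([C@@]2(C)[C@H](C)[C@@]3(C)[C@@H]4OO[C@@](C)(C=C4C)[C@@H]23)c(C)c(=O)c1C | intermediate
21 | CNP0183511.1, single enantiomer of 20 as given | COc1oc([C@@]2(C)[C@H](C)[C@@]3(C)[C@@H]4OO[C@@](C)(C=C4C)[C@@H]23)c(C)c(=O)c1C | target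

Total step count: 10. Longest linear sequence: 9 steps (steps 1–6, then 8, 9, 10); step 7 is a one-step side branch.

Steps most likely to fail

1. Step 8. The volatile dienyl iodide may undergo incomplete or geometry-eroding metalation, giving isomeric tetraenes that cannot enter the 8π manifold; the thermodynamic partition between the two ring-fusion diastereomers in the reversible 6π closure is a second concern. Fallback (reversed polarity, no organolithium): setting out from 12, Miyaura borylation (B2pin2, PdCl2(PPh3)2/2 PPh3, KOPh, toluene, 50 °C) should give with retention the dienyl boronate 2-methoxy-3,5-dimethyl-6-[(2E,4Z)-4-methyl-5-(4,4,5,5-tetramethyl-1,3,2-dioxaborolan-2-yl)penta-2,4-dien-2-yl]-4H-pyran-4-one F1. Suzuki–Miyaura coupling of F1 with iodide 14 (Pd(PPh3)4, TlOEt, THF/H2O, rt) should give tetraene 17, which cyclises as before, so the route is rejoined at 19.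

2. Step 10. The chiral base may discriminate poorly between the two enantiomers, so that the recovered endoperoxide stays of low enantiomeric purity at acceptable conversion. Fallback (physical resolution before oxygenation): setting out from 19, preparative HPLC on a polysaccharide chiral stationary phase should give the target-series enantiomer of the bicyclo[4.2.0]octadiene F2, kept cold to avoid any retro-electrocyclization. The singlet-oxygen cycloaddition of step 9 applied to it should give 21 directly, so the route is rejoined at 21.

3. Step 9. Ene-type hydroperoxidation at the allylic methyl groups, attack on the wrong face, or sensitised degradation of the pyrone may compete with the [4+2] addition. Fallback (different mechanism, no light): setting out from 19, a radical-cation-catalysed cycloaddition of triplet oxygen (tris(4-bromophenyl)aminium hexachloroantimonate, 5 mol %, O2, CH2Cl2, −78 °C, dark) should add O2 only across the 1,3-diene, again from the convex face, and rejoin the route at 20. This fallback makes no new compound (F0).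

Further compounds

F1 | step 8 | 2-methoxy-3,5-dimethyl-6-[(2E,4Z)-4-methyl-5-(4,4,5,5-tetramethyl-1,3,2-dioxaborolan-2-yl)penta-2,4-dien-2-yl]-4H-pyran-4-one | COc1oc(/C(C)=C/C(C)=C\B2OC(C)(C)C(C)(C)O2)c(C)c(=O)c1C
F2 | step 10 | single enantiomer (target series) of 2-methoxy-3,5-dimethyl-6-(1,3,5,7,8-pentamethylbicyclo[4.2.0]octa-2,4-dien-7-yl)-4H-pyran-4-one | COc1oc([C@@]2(C)[C@H](C)[C@@]3(C)C=C(C)C=C(C)[C@@H]23)c(C)c(=O)c1C
F0 | step 9 | none | none
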